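**Retrosynthetic overview**
- Ring C is closed last, at O1–C2, by oxidative cyclisation of a 2'-hydroxy-α-methoxydihydrochalcone; C2 is set trans to the existing C3 centre.
- The o-hydroxyaryl ketone comes from N–O hydrogenolysis of a 1,2-benzisoxazole. Its isoxazole ring is made in the key step, a (3+2) cycloaddition of a chiral nitrile oxide with 3,4,5-trimethoxybenzyne, which forms the future O1–C8a and C4–C4a bonds together.
- The nitrile oxide comes from an (R)-2-methoxy-3-arylpropanoate, made by Cu-catalysed opening of methyl (R)-glycidate with the ring B aryl Grignard; glycidate C2 becomes C3 of the target.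
- Ring order: rings A and B are bought as arenes; the isoxazole ring (temporary, fused to ring A) is formed first, ring C last.

Assumption: methyl (R)-glycidate (made on scale from L-serine), 3,4,5-trimethoxyphenol and 2-methoxyresorcinol are bought.

**Route**

Step 1
Reactants: 1 3,4,5-trimethoxyphenol
Product: 2 2-bromo-3,4,5-trimethoxyphenol
Conditions: NBS (1.0 equiv), CH2Cl2, −78 °C to 0 °C
Reagents that add atoms: N-bromosuccinimide, O=C1CCC(=O)N1Br
Why: Electrophilic aromatic bromination of the activated phenol goes ortho to the OH (the two free positions are equivalent and the para position is blocked), and one equivalent at low temperature stops at the monobromide.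

Step 2
Reactants: 2 2-bromo-3,4,5-trimethoxyphenol
Product: 5 3,4,5-trimethoxy-2-(trimethylsilyl)phenyl trifluoromethanesulfonate, via silyl ether 3 (not isolated), via lithium phenoxide 4 (not isolated)
Conditions: HMDS, THF, 70 °C, then evaporate; n-BuLi, THF, −78 °C; Tf2O, −78 °C to rt
Reagents that add atoms: hexamethyldisilazane, C[Si](C)(C)N[Si](C)(C)C; trifluoromethanesulfonic anhydride, O=S(=O)(OS(=O)(=O)C(F)(F)F)C(F)(F)F
Why: O-silylation, bromine–lithium exchange and anionic 1,3 O-to-C silyl migration (retro-Brook rearrangement) place the silyl group ortho to the phenoxide, which is then triflated to give the Kobayashi-type aryne precursor.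

Step 3
Reactants: 6 2-methoxybenzene-1,3-diol (2-methoxyresorcinol)
Product: 7 2-methoxy-1,3-bis(methoxymethoxy)benzene
Conditions: MOMCl (2.4 equiv), i-Pr2NEt, CH2Cl2, 0 °C to rt
Reagents that add atoms: chloromethyl methyl ether, COCCl
Why: Williamson-type O-alkylation of both phenols gives methoxymethyl acetal ethers that survive the organometallic, fluoride, hydrogenation and DDQ steps and are removed by acid at the end.

Step 4
Reactants: 7 2-methoxy-1,3-bis(methoxymethoxy)benzene
Product: 9 5-iodo-2-methoxy-1,3-bis(methoxymethoxy)benzene, via aryl boronate 8 (not isolated)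
Conditions: [Ir(cod)OMe]2 (1.5 mol%), dtbpy (3 mol%), B2pin2 (0.6 equiv), THF, 80 °C; evaporate; CuI (10 mol%), 1,10-phenanthroline (20 mol%), KI (1.5 equiv), MeOH/H2O, air, 80 °C
Reagents that add atoms: potassium iodide, [K+].[I-]
Why: Iridium-catalysed C–H borylation is sterically governed and takes the only ring C–H without an ortho substituent (C5, para to the methoxy group), and Cu-catalysed aerobic ipso-iododeboronation then puts iodine on that same carbon, which electrophilic halogenation would not reach.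

Step 5
Reactants: 9 5-iodo-2-methoxy-1,3-bis(methoxymethoxy)benzene; 10 methyl (2R)-oxirane-2-carboxylate (methyl (R)-glycidate)
Product: 12 methyl (2R)-2-hydroxy-3-[4-methoxy-3,5-bis(methoxymethoxy)phenyl]propanoate, via aryl Grignard 11 (not isolated)
Conditions: i-PrMgCl·LiCl, THF, −15 °C; then CuI (10 mol%), 10, −40 °C to −20 °C; aq NH4Cl
Reagents that add atoms: none
Why: Iodine–magnesium exchange followed by Cu-catalysed SN2 epoxide opening at the unsubstituted CH2 (faster than ester attack at −40 °C) forms the aryl–CH2 bond without touching the bought stereocentre, which becomes C3 of the target.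

Step 6
Reactants: 12 methyl (2R)-2-hydroxy-3-[4-methoxy-3,5-bis(methoxymethoxy)phenyl]propanoate
Product: 13 methyl (2R)-2-methoxy-3-[4-methoxy-3,5-bis(methoxymethoxy)phenyl]propanoate
Conditions: MeI (5 equiv), Ag2O (2 equiv), MeCN, rt, dark
Reagents that add atoms: iodomethane, CI
Why: Purdie O-methylation under neutral, non-enolising conditions installs the C3 methyl ether with the α-stereocentre intact.

Step 7
Reactants: 13 methyl (2R)-2-methoxy-3-[4-methoxy-3,5-bis(methoxymethoxy)phenyl]propanoate
Product: 15 (2R)-2-methoxy-3-[4-methoxy-3,5-bis(methoxymethoxy)phenyl]propanal oxime (E/Z mixture), via aldehyde 14 (not isolated)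
Conditions: i-Bu2AlH (1.1 equiv), CH2Cl2, −78 °C; then MeOH, NH2OH·HCl, pyridine, −78 °C to rt
Reagents that add atoms: hydroxylamine hydrochloride, Cl.NO
Why: The α-alkoxy ester gives a chelated aluminium hemiacetal that holds the aldehyde oxidation level at −78 °C (partial ester reduction), and condensation with hydroxylamine in the same flask traps the epimerisable α-methoxy aldehyde as its oxime before it can racemise.

Step 8
Reactants: 15 (2R)-2-methoxy-3-[4-methoxy-3,5-bis(methoxymethoxy)phenyl]propanal oxime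
Product: 16 (2R)-N-hydroxy-2-methoxy-3-[4-methoxy-3,5-bis(methoxymethoxy)phenyl]propanimidoyl chloride
Conditions: NCS (1.05 equiv), DMF, 0 °C to rt; aqueous work-up, used crude
Reagents that add atoms: N-chlorosuccinimide, O=C1CCC(=O)N1Cl
Why: Electrophilic chlorination of the aldoxime carbon gives the hydroximoyl chloride, the storable nitrile oxide precursor, and washing out the succinimide keeps it from adding to the aryne in the next step.

Step 9
Reactants: 16 (2R)-N-hydroxy-2-methoxy-3-[4-methoxy-3,5-bis(methoxymethoxy)phenyl]propanimidoyl chloride; 5 3,4,5-trimethoxy-2-(trimethylsilyl)phenyl trifluoromethanesulfonate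
Product: 19 3-{(1R)-1-methoxy-2-[4-methoxy-3,5-bis(methoxymethoxy)phenyl]ethyl}-4,5,6-trimethoxy-1,2-benzoxazole, via nitrile oxide 17 (not isolated), via aryne 18 (not isolated)
Conditions: 5 (1.5 equiv), CsF (4 equiv), MeCN, rt; 16 added by syringe pump over 3 h
Reagents that add atoms: none
Why: Fluoride unmasks 3,4,5-trimethoxybenzyne and dehydrochlorinates 16 to the nitrile oxide, and the two join in a concerted 1,3-dipolar (3+2) cycloaddition (the key step) that forms the future O1–C8a and C4–C4a bonds at once, the oxygen terminus expected to bond to the aryne carbon remote from the flanking methoxy group as in 3-methoxybenzyne additions, while the α-methoxy stereocentre is a spectator.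

Step 10
Reactants: 19 3-{(1R)-1-methoxy-2-[4-methoxy-3,5-bis(methoxymethoxy)phenyl]ethyl}-4,5,6-trimethoxy-1,2-benzoxazole
Product: 21 (2R)-1-(6-hydroxy-2,3,4-trimethoxyphenyl)-2-methoxy-3-[4-methoxy-3,5-bis(methoxymethoxy)phenyl]propan-1-one, via ketimine 20 (not isolated)
Conditions: H2 (1 atm), 5% Pd/C, EtOAc/MeOH, rt; then 10% aq citric acid, THF, rt
Reagents that add atoms: water, O
Why: Hydrogenolysis of the weak N–O bond opens the isoxazole ring to the o-hydroxyaryl N–H ketimine, and mild acidic hydrolysis gives the ketone without enolisation, so C3 stays (R).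

Step 11
Reactants: 21 (2R)-1-(6-hydroxy-2,3,4-trimethoxyphenyl)-2-methoxy-3-[4-methoxy-3,5-bis(methoxymethoxy)phenyl]propan-1-one
Product: 22 (2R,3R)-3,5,6,7-tetramethoxy-2-[4-methoxy-3,5-bis(methoxymethoxy)phenyl]-2,3-dihydro-4H-chromen-4-one
Conditions: DDQ (1.15 equiv), 1,4-dioxane, rt to 40 °C
Reagents that add atoms: none
Why: DDQ abstracts hydride from the benzylic CH2 activated by the para-methoxy group and the phenol captures the electron-poor benzylic carbon (oxidative cyclisation, dehydrogenative C–O coupling) to close ring C, the aryl group going trans-diequatorial to the C3 methoxy group so that the bought (3R) centre fixes (2R).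

Step 12
Reactants: 22 (2R,3R)-3,5,6,7-tetramethoxy-2-[4-methoxy-3,5-bis(methoxymethoxy)phenyl]-2,3-dihydro-4H-chromen-4-one
Product: 23 (2R,3R)-2-(3,5-dihydroxy-4-methoxyphenyl)-3,5,6,7-tetramethoxy-2,3-dihydro-4H-chromen-4-one (target)
Conditions: 3 M HCl, MeOH, 45 °C
Reagents that add atoms: none
Why: Acid-catalysed acetal methanolysis removes both methoxymethyl groups, and because the 2,3-trans isomer is the thermodynamic one and no base is present neither stereocentre is scrambled.

**Compound list**

1 | 3,4,5-trimethoxyphenol | COc1cc(O)cc(OC)c1OC | starting material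
2 | 2-bromo-3,4,5-trimethoxyphenol | COc1cc(O)c(Br)c(OC)c1OC | intermediate
3 | (2-bromo-3,4,5-trimethoxyphenoxy)trimethylsilane | COc1cc(O[Si](C)(C)C)c(Br)c(OC)c1OC | intermediate
4 | lithium 3,4,5-trimethoxy-2-(trimethylsilyl)phenoxide | COc1cc([O-])c([Si](C)(C)C)c(OC)c1OC.[Li+] | intermediate
5 | 3,4,5-trimethoxy-2-(trimethylsilyl)phenyl trifluoromethanesulfonate | COc1cc(OS(=O)(=O)C(F)(F)F)c([Si](C)(C)C)c(OC)c1OC | intermediate
6 | 2-methoxybenzene-1,3-diol | COc1c(O)cccc1O | starting material
7 | 2-methoxy-1,3-bis(methoxymethoxy)benzene | COCOc1cccc(OCOC)c1OC | intermediate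
8 | 2-[4-methoxy-3,5-bis(methoxymethoxy)phenyl]-4,4,5,5-tetramethyl-1,3,2-dioxaborolane | COCOc1cc(B2OC(C)(C)C(C)(C)O2)cc(OCOC)c1OC | intermediate
9 | 5-iodo-2-methoxy-1,3-bis(methoxymethoxy)benzene | COCOc1cc(I)cc(OCOC)c1OC | intermediate
10 | methyl (2R)-oxirane-2-carboxylate | COC(=O)[C@H]1CO1 | starting material
11 | [4-methoxy-3,5-bis(methoxymethoxy)phenyl]magnesium chloride | COCOc1cc([Mg]Cl)cc(OCOC)c1OC | intermediate
12 | methyl (2R)-2-hydroxy-3-[4-methoxy-3,5-bis(methoxymethoxy)phenyl]propanoate | COC(=O)[C@H](O)Cc1cc(OCOC)c(OC)c(OCOC)c1 | intermediate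
13 | methyl (2R)-2-methoxy-3-[4-methoxy-3,5-bis(methoxymethoxy)phenyl]propanoate | COC(=O)[C@H](OC)Cc1cc(OCOC)c(OC)c(OCOC)c1 | intermediate
14 | (2R)-2-methoxy-3-[4-methoxy-3,5-bis(methoxymethoxy)phenyl]propanal | O=C[C@H](OC)Cc1cc(OCOC)c(OC)c(OCOC)c1 | intermediate
15 | (2R)-2-methoxy-3-[4-methoxy-3,5-bis(methoxymethoxy)phenyl]propanal oxime (E/Z mixture) | ON=C[C@H](OC)Cc1cc(OCOC)c(OC)c(OCOC)c1 | intermediate
16 | (2R)-N-hydroxy-2-methoxy-3-[4-methoxy-3,5-bis(methoxymethoxy)phenyl]propanimidoyl chloride | ON=C(Cl)[C@H](OC)Cc1cc(OCOC)c(OC)c(OCOC)c1 | intermediate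
17 | (2R)-2-methoxy-3-[4-methoxy-3,5-bis(methoxymethoxy)phenyl]propanenitrile N-oxide | [O-][N+]#C[C@H](OC)Cc1cc(OCOC)c(OC)c(OCOC)c1 | intermediate
18 | 3,4,5-trimethoxybenzyne (1,2-didehydro-3,4,5-trimethoxybenzene) | COC1=C(OC)C(OC)=CC#C1 | intermediate
19 | 3-{(1R)-1-methoxy-2-[4-methoxy-3,5-bis(methoxymethoxy)phenyl]ethyl}-4,5,6-trimethoxy-1,2-benzoxazole | COc1cc2onc([C@H](OC)Cc3cc(OCOC)c(OC)c(OCOC)c3)c2c(OC)c1OC | intermediate
20 | 2-{(2R)-1-imino-2-methoxy-3-[4-methoxy-3,5-bis(methoxymethoxy)phenyl]propyl}-3,4,5-trimethoxyphenol | COc1cc(O)c(C(=N)[C@H](OC)Cc2cc(OCOC)c(OC)c(OCOC)c2)c(OC)c1OC | intermediate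
21 | (2R)-1-(6-hydroxy-2,3,4-trimethoxyphenyl)-2-methoxy-3-[4-methoxy-3,5-bis(methoxymethoxy)phenyl]propan-1-one | COc1cc(O)c(C(=O)[C@H](OC)Cc2cc(OCOC)c(OC)c(OCOC)c2)c(OC)c1OC | intermediate
22 | (2R,3R)-3,5,6,7-tetramethoxy-2-[4-methoxy-3,5-bis(methoxymethoxy)phenyl]-2,3-dihydro-4H-chromen-4-one | COc1cc2c(c(OC)c1OC)C(=O)[C@H](OC)[C@@H](c1cc(OCOC)c(OC)c(OCOC)c1)O2 | intermediate
23 | (2R,3R)-2-(3,5-dihydroxy-4-methoxyphenyl)-3,5,6,7-tetramethoxy-2,3-dihydro-4H-chromen-4-one | COc1cc2c(c(OC)c1OC)C(=O)[C@H](OC)[C@@H](c1cc(O)c(OC)c(O)c1)O2 | target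

**Step count and risks**

Total steps: 12. Longest linear sequence: 10 steps (steps 3 to 12); the aryne precursor (steps 1 and 2) joins at step 9.

Steps most likely to fail:

Step 9. The aliphatic nitrile oxide 17 may dimerise to the furoxan faster than the aryne traps it, and the selectivity for the 4,5,6-trimethoxy over the 5,6,7-trimethoxy benzisoxazole is predicted by analogy, not known for this aryne. The fallback makes the aryl ketone by organolithium acylation instead of cycloaddition. It sets out from bromophenol 2 and ester 13. Phenol 2 is benzylated (BnBr, K2CO3, DMF) to 1-(benzyloxy)-2-bromo-3,4,5-trimethoxybenzene F1. Bromine–lithium exchange (n-BuLi, THF, −78 °C) and addition of 13 at −78 °C give, through the chelated tetrahedral adduct, (2R)-1-[6-(benzyloxy)-2,3,4-trimethoxyphenyl]-2-methoxy-3-[4-methoxy-3,5-bis(methoxymethoxy)phenyl]propan-1-one F2. Hydrogenolysis of the benzyl ether (H2, Pd/C, EtOAc) comes back to the route at ketone 21.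

Step 11. DDQ may oxidise the electron-rich free phenol, over-dehydrogenate the product to the 3-methoxyflavone, or the cation may lose the C3 proton, which would erase the stereocentre. The fallback moves the benzylic oxidation ahead of phenol unmasking and closes the ring by ionisation. It sets out from benzisoxazole 19. DDQ in AcOH/CH2Cl2 gives 2-methoxy-1-[4-methoxy-3,5-bis(methoxymethoxy)phenyl]-2-(4,5,6-trimethoxy-1,2-benzoxazol-3-yl)ethyl acetate F3 as a mixture of epimers at the acetoxy carbon. Hydrogenolysis and hydrolysis as in step 10 give 3-(6-hydroxy-2,3,4-trimethoxyphenyl)-2-methoxy-1-[4-methoxy-3,5-bis(methoxymethoxy)phenyl]-3-oxopropyl acetate F4. Catalytic PPTS or BF3·OEt2 in CH2Cl2 ionises the benzylic acetate of either epimer and the phenol closes to the trans product, coming back to the route at 22.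

Step 5. The aryl Grignard may attack the ester of the glycidate or the epoxide may be opened by halide instead. The fallback uses an ester-free epoxide and adjusts the oxidation level afterwards. It sets out from iodide 9. Grignard 11 with CuI opens commercial (R)-tert-butyldimethylsilyl glycidyl ether at its CH2 to give (2R)-1-[tert-butyl(dimethyl)silyl]oxy-3-[4-methoxy-3,5-bis(methoxymethoxy)phenyl]propan-2-ol F5. Methylation (NaH, MeI, THF) gives tert-butyl{[(2R)-2-methoxy-3-[4-methoxy-3,5-bis(methoxymethoxy)phenyl]propyl]oxy}dimethylsilane F6. Desilylation (TBAF, THF) gives (2R)-2-methoxy-3-[4-methoxy-3,5-bis(methoxymethoxy)phenyl]propan-1-ol F7. Dess–Martin oxidation comes back to the route at aldehyde 14, which is oximated to 15 as in step 7.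

**Further compounds**

F1 | step 9 | 1-(benzyloxy)-2-bromo-3,4,5-trimethoxybenzene | COc1cc(OCc2ccccc2)c(Br)c(OC)c1OC
F2 | step 9 | (2R)-1-[6-(benzyloxy)-2,3,4-trimethoxyphenyl]-2-methoxy-3-[4-methoxy-3,5-bis(methoxymethoxy)phenyl]propan-1-one | COc1cc(OCc2ccccc2)c(C(=O)[C@H](OC)Cc2cc(OCOC)c(OC)c(OCOC)c2)c(OC)c1OC
F3 | step 11 | 2-methoxy-1-[4-methoxy-3,5-bis(methoxymethoxy)phenyl]-2-(4,5,6-trimethoxy-1,2-benzoxazol-3-yl)ethyl acetate (methoxy-bearing carbon as in 19, both epimers at the acetoxy carbon) | COc1cc2onc([C@H](OC)C(OC(C)=O)c3cc(OCOC)c(OC)c(OCOC)c3)c2c(OC)c1OC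
F4 | step 11 | 3-(6-hydroxy-2,3,4-trimethoxyphenyl)-2-methoxy-1-[4-methoxy-3,5-bis(methoxymethoxy)phenyl]-3-oxopropyl acetate (methoxy-bearing carbon as in 21, both epimers at the acetoxy carbon) | COc1cc(O)c(C(=O)[C@H](OC)C(OC(C)=O)c2cc(OCOC)c(OC)c(OCOC)c2)c(OC)c1OC
F5 | step 5 | (2R)-1-[tert-butyl(dimethyl)silyl]oxy-3-[4-methoxy-3,5-bis(methoxymethoxy)phenyl]propan-2-ol | CC(C)(C)[Si](C)(C)OC[C@H](O)Cc1cc(OCOC)c(OC)c(OCOC)c1
F6 | step 5 | tert-butyl{[(2R)-2-methoxy-3-[4-methoxy-3,5-bis(methoxymethoxy)phenyl]propyl]oxy}dimethylsilane | CC(C)(C)[Si](C)(C)OC[C@H](OC)Cc1cc(OCOC)c(OC)c(OCOC)c1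
F7 | step 5 | (2R)-2-methoxy-3-[4-methoxy-3,5-bis(methoxymethoxy)phenyl]propan-1-ol | OC[C@H](OC)Cc1cc(OCOC)c(OC)c(OCOC)c1
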